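**Plan**

1. Numbering: ring A = C1, C2, C3 (Br), C4 (CH3 and the side chain C1'–C4'), C5 (H), C10 (CH3); ring B = C5, C6, C7, C8 (exocyclic C12), C9 (H and benzylic C11), C10.
2. Cuts, in retrosynthetic order: the C3'=C4' alkene (Wittig) and the acid (ester); then, with C11 back at the ketone level and the C8=C9 and C5=C6 unsaturation restored, both ring B bonds C9–C10 and C7–C8 in one Diels–Alder disconnection; then the C5–C6 vinyl bond (Stille) and the C4 quaternary centre (1,2-shift).
3. Enabling feature: ring B holds C8 and C9 side by side between C7 and the quaternary C10, so C10–C5–C6–C7 can be a vinylcyclohexene diene carried by ring A, and C8, C9, C11, C12 are the four carbons of an aryl but-2-ynone.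
4. Forward order: ring A starts as a cyclohexenone that receives the side chain and is elaborated to the bromo diene; the aryl ynone is made in parallel; the cycloaddition closes ring B; alkene and ketone adjustment follow and the side-chain alkene is made last.
5. Stereochemistry: an oxazaborolidine reduction sets a carbinol centre that is passed on through a hydroxyl-directed epoxide and a Wharton transposition to the tertiary carbinol, and from there to C3 and C4 by a stereospecific anti 1,2-shift; C10 comes from diene-face selection by the pseudoaxial C4 methyl; C5 from hydrogenation anti to both axial methyls; C9 from protonation of a dienol anti to the C10 methyl.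

Key step: step 14

Assumption: in step 2 the α-methyl-substituted alkenyl arm of enone 5 is taken to act as the large group in the oxazaborolidine reduction, so the (S)-catalyst should give the (R)-alcohol; the (R)-catalyst would be used if the sense proved opposite.

**Route**

Step 1
Reactants: 1 (3-bromopropoxy)(tert-butyl)dimethylsilane; 2 3-ethoxy-2-methylcyclohex-2-en-1-one
Product: 5 3-(3-{[tert-butyl(dimethyl)silyl]oxy}propyl)-2-methylcyclohex-2-en-1-one, via Grignard reagent 3 (not isolated), via tertiary carbinol 4 (not isolated)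
Conditions: Mg turnings, THF, 40 °C; then 2, THF, 0 °C → rt; then 1 M HCl, 0 °C, 30 min
Reagents that add atoms: magnesium, [Mg] (present in 3 only); water, O (carbonyl oxygen of 5)
Why: Stork–Danheiser alkylation, in which the Grignard reagent adds 1,2 to the vinylogous ester and cold dilute acid ionises the tertiary allylic carbinol and hydrolyses the enol ether to the transposed 2,3-disubstituted enone, under conditions brief enough for a primary TBS ether to survive.

Step 2
Reactants: 5 3-(3-{[tert-butyl(dimethyl)silyl]oxy}propyl)-2-methylcyclohex-2-en-1-one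
Product: 6 (1R)-3-(3-{[tert-butyl(dimethyl)silyl]oxy}propyl)-2-methylcyclohex-2-en-1-ol
Conditions: (S)-1-methyl-3,3-diphenyltetrahydro-1H,3H-pyrrolo[1,2-c][1,3,2]oxazaborole (20 mol%), BH3·SMe2 (0.7 equiv), THF, −20 °C; MeOH
Reagents that add atoms: none
Why: Corey–Bakshi–Shibata reduction, in which the ketone binds the ring boron with its α-methyl-substituted alkenyl arm (the large group) turned away from the catalyst and hydride is delivered to one carbonyl face to give the (R)-allylic alcohol, 1,2-reduction being much faster than hydroboration of the tetrasubstituted alkene.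

Step 3
Reactants: 6 (1R)-3-(3-{[tert-butyl(dimethyl)silyl]oxy}propyl)-2-methylcyclohex-2-en-1-ol
Product: 7 (1R,2R,6R)-6-(3-{[tert-butyl(dimethyl)silyl]oxy}propyl)-1-methyl-7-oxabicyclo[4.1.0]heptan-2-ol
Conditions: VO(acac)2 (5 mol%), t-BuOOH (1.5 equiv, in decane), CH2Cl2, 0 °C → rt
Reagents that add atoms: tert-butyl hydroperoxide, CC(C)(C)OO
Why: Hydroxyl-directed epoxidation through the vanadium alkoxide–alkylperoxide complex, which delivers oxygen to the alkene face syn to the hydroxyl, so that both epoxide centres (C4 and C5) are set by the carbinol centre.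

Step 4
Reactants: 7 (1R,2R,6R)-6-(3-{[tert-butyl(dimethyl)silyl]oxy}propyl)-1-methyl-7-oxabicyclo[4.1.0]heptan-2-ol
Product: 8 (1S,6R)-6-(3-{[tert-butyl(dimethyl)silyl]oxy}propyl)-1-methyl-7-oxabicyclo[4.1.0]heptan-2-one
Conditions: Dess–Martin periodinane, NaHCO3, CH2Cl2, 0 °C → rt
Reagents that add atoms: none
Why: Dess–Martin oxidation of the secondary alcohol under buffered conditions that leave the tetrasubstituted epoxide and the silyl ether intact, the stereochemical information now residing in the epoxide alone.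

Step 5
Reactants: 8 (1S,6R)-6-(3-{[tert-butyl(dimethyl)silyl]oxy}propyl)-1-methyl-7-oxabicyclo[4.1.0]heptan-2-one
Product: 10 (1R)-1-(3-{[tert-butyl(dimethyl)silyl]oxy}propyl)-2-methylcyclohex-2-en-1-ol, via epoxy hydrazone 9 (not isolated)
Conditions: N2H4·H2O (3 equiv), AcOH (0.3 equiv), MeOH, 0 °C → rt
Reagents that add atoms: hydrazine, NN (nitrogen present in 9 only)
Why: Wharton transposition, in which the epoxy hydrazone tautomerises to a diazene that opens the epoxide at the α-carbon and loses N2, so that the alkene moves to C3=C4 and the oxygen stays on C5 with its configuration unchanged, giving the (R)-tertiary allylic alcohol.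

Step 6
Reactants: 10 (1R)-1-(3-{[tert-butyl(dimethyl)silyl]oxy}propyl)-2-methylcyclohex-2-en-1-ol
Product: 11 (2R,3R)-3-bromo-2-(3-{[tert-butyl(dimethyl)silyl]oxy}propyl)-2-methylcyclohexan-1-one
Conditions: NBS (1.1 equiv), CH2Cl2, −20 → 0 °C, dark
Reagents that add atoms: N-bromosuccinimide, O=C1CCC(=O)N1Br
Why: Bromonium-induced semipinacol rearrangement, in which Br+ adds to the alkene face opposite the pseudoaxial side chain (allylic 1,2-strain with the 2-methyl group keeps the larger carbinol substituent axial) and the chain then shifts antiperiplanar from the carbinol carbon C5 to the tertiary cationic carbon C4 as the ketone forms, so that bromine and chain end up trans and the carbinol configuration is transferred without loss to C3 (R) and C4 (R).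

Step 7
Reactants: 11 (2R,3R)-3-bromo-2-(3-{[tert-butyl(dimethyl)silyl]oxy}propyl)-2-methylcyclohexan-1-one
Product: 13 (2R,3R)-3-bromo-2-(3-{[tert-butyl(dimethyl)silyl]oxy}propyl)-2,6-dimethylcyclohexan-1-one (both C6 epimers), via lithium enolate 12 (not isolated)
Conditions: LiN(iPr)2 (1.05 equiv), THF, −78 °C; MeI, −78 → −20 °C
Reagents that add atoms: iodomethane, CI
Why: Kinetic enolate alkylation at the only enolisable position (C10), whose epimers converge in step 8, with the bromide safe because it sits β to the carbonyl across a quaternary carbon (no E1cB path) and the silyl ether inert to the base.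

Step 8
Reactants: 13 (2R,3R)-3-bromo-2-(3-{[tert-butyl(dimethyl)silyl]oxy}propyl)-2,6-dimethylcyclohexan-1-one
Product: 15 (5R,6R)-5-bromo-6-(3-{[tert-butyl(dimethyl)silyl]oxy}propyl)-2,6-dimethylcyclohex-1-en-1-yl trifluoromethanesulfonate, via potassium enolate 14 (not isolated)
Conditions: KN(SiMe3)2, THF, −78 → 0 °C; PhNTf2, −78 °C → rt
Reagents that add atoms: N-phenylbis(trifluoromethanesulfonimide), O=S(=O)(N(c1ccccc1)S(=O)(=O)C(F)(F)F)C(F)(F)F
Why: Enol triflate formation by O-sulfonylation of the potassium enolate, which can form only toward C10 because C4 is quaternary, as is routine for 2,2,6-trisubstituted cyclohexanones.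

Step 9
Reactants: 15 (5R,6R)-5-bromo-6-(3-{[tert-butyl(dimethyl)silyl]oxy}propyl)-2,6-dimethylcyclohex-1-en-1-yl trifluoromethanesulfonate; 16 tributyl(ethenyl)stannane
Product: 17 tert-butyl{3-[(1R,6R)-6-bromo-2-ethenyl-1,3-dimethylcyclohex-2-en-1-yl]propoxy}dimethylsilane
Conditions: Pd(PPh3)4 (5 mol%), LiCl (3 equiv), THF, 65 °C
Reagents that add atoms: none
Why: Stille cross-coupling of the hindered enol triflate with the vinylstannane (chloride-assisted transmetalation), in which triphenylphosphine-ligated zerovalent palladium inserts into the C–OTf bond far faster than into the secondary alkyl C–Br bond.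

Step 10
Reactants: 18 methyl 3-formyl-4-hydroxybenzoate
Product: 19 methyl 3-bromo-5-formyl-4-hydroxybenzoate
Conditions: Br2 (1.05 equiv), NaOAc, AcOH, rt
Reagents that add atoms: bromine, BrBr
Why: Electrophilic aromatic bromination directed by the phenol to its single free ortho position, the para position being blocked by the ester.

Step 11
Reactants: 19 methyl 3-bromo-5-formyl-4-hydroxybenzoate
Product: 20 methyl 3-bromo-5-formyl-4-(methoxymethoxy)benzoate
Conditions: MOMCl, iPr2NEt, CH2Cl2, 0 °C → rt
Reagents that add atoms: chloromethyl methyl ether, COCCl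
Why: O-Alkylation of the acidic phenol to the MOM acetal, which masks it through the Grignard addition, the cycloaddition and the photolysis, where a free ortho-hydroxy ketone would cyclise or quench the excited state.

Step 12
Reactants: 20 methyl 3-bromo-5-formyl-4-(methoxymethoxy)benzoate; 21 prop-1-yn-1-ylmagnesium bromide
Product: 22 methyl 3-bromo-5-(1-hydroxybut-2-yn-1-yl)-4-(methoxymethoxy)benzoate (racemic carbinol)
Conditions: THF, −78 → −20 °C; aq. NH4Cl
Reagents that add atoms: none
Why: Chemoselective 1,2-addition of an alkynyl Grignard reagent to the aldehyde at low temperature, where the methyl ester and the aryl bromide do not react.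

Step 13
Reactants: 22 methyl 3-bromo-5-(1-hydroxybut-2-yn-1-yl)-4-(methoxymethoxy)benzoate
Product: 23 methyl 3-bromo-5-(but-2-ynoyl)-4-(methoxymethoxy)benzoate
Conditions: MnO2 (activated, excess), CH2Cl2, rt
Reagents that add atoms: none
Why: MnO2 oxidation of a benzylic propargylic alcohol to the ynone under neutral conditions that leave the MOM acetal and the ester untouched.

Step 14
Reactants: 17 tert-butyl{3-[(1R,6R)-6-bromo-2-ethenyl-1,3-dimethylcyclohex-2-en-1-yl]propoxy}dimethylsilane; 23 methyl 3-bromo-5-(but-2-ynoyl)-4-(methoxymethoxy)benzoate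
Product: 24 Diels–Alder adduct, the ring B 1,4-cyclohexadiene (C5=C6, C8=C9) with the C11 aryl ketone, (3R,4R,10R) in the numbering above
Conditions: 23 (1.5 equiv), toluene (2 M), BHT (cat.), 120 °C, sealed tube
Reagents that add atoms: none
Why: Thermal, concerted but asynchronous normal-demand Diels–Alder reaction, suprafacial on both partners, in which the unsubstituted diene terminus C7 (largest HOMO coefficient) bonds first to the ynone β-carbon C8 and the carbonyl-bearing C9 then closes onto the fully substituted C10. The closest known reaction type is the cycloaddition of 2,6,6-trisubstituted 1-vinylcyclohexenes with acetylenic esters and ketones used to build ring B of drimanes. Ring B is closed by an intermolecular [4+2] cycloaddition that forms C7–C8 and C9–C10 in one operation and leaves a 1,4-cyclohexadiene. The single new stereocentre, C10, is controlled by the ring A half-chair, in which bromine and the side chain are equatorial and the C4 methyl is pseudoaxial, so the ynone adds to the diene face opposite that methyl and the C10 methyl ends up cis to it. The step needs regioselectivity (C7 to C8, not to C9), secured by the frontier-orbital polarisation of both partners and by the slim, linear alkyne that can reach the crowded C10, and diene-face selectivity, secured by the pseudoaxial C4 methyl. The ester- and bromine-bearing aryl ketone keeps the ynone electron-poor enough to react at a temperature the diene tolerates.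

Step 15
Reactants: 24 Diels–Alder adduct
Product: 25 trans-fused Δ8 enone, (3R,4R,5S,10R), with the C5–C6 alkene saturated
Conditions: [Ir(cod)(PCy3)(py)]PF6 (10 mol%), H2 (1–4 atm), CH2Cl2, rt
Reagents that add atoms: none
Why: Homogeneous hydrogenation with the cationic iridium catalyst, which reduces the hindered trisubstituted C5–C6 alkene but leaves the tetrasubstituted electron-poor C8–C9 enone and both C–Br bonds, and delivers hydrogen to the face opposite the axial C4 and C10 methyls so that C5–H is trans to the C10 methyl.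

Step 16
Reactants: 25 trans-fused Δ8 enone
Product: 26 β,γ-unsaturated ketone with the exocyclic C8=C12 methylene and C9–H, (3R,4R,5S,9R,10R)
Conditions: hν (350 nm, Pyrex), 1,2-dimethylimidazole (0.2 equiv), degassed MeCN, 0 °C, stopped at partial conversion and recycled
Reagents that add atoms: none
Why: Photochemical deconjugation by photoenolisation, in which the excited ketone abstracts an allylic hydrogen from the C12 methyl (the only γ-carbon cis to the carbonyl) through a six-membered 1,5-shift and the resulting exocyclic dienol is reprotonated at C9 under base catalysis from the face opposite the axial C10 methyl, giving the equatorial acyl group that is also the thermodynamic epimer.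

Step 17
Reactants: 26 β,γ-unsaturated ketone (MOM ether)
Product: 28 ortho-hydroxyaryl ketone (free phenol), via aryl trimethylsilyl ether 27 (not isolated)
Conditions: TMSOTf (2 equiv), 2,2'-bipyridyl (3 equiv), CH2Cl2, 0 °C; then H2O
Reagents that add atoms: trimethylsilyl trifluoromethanesulfonate, C[Si](C)(C)OS(=O)(=O)C(F)(F)F (silyl group present in 27 only)
Why: Non-protic Lewis-acid cleavage of an aromatic MOM ether through the aryl silyl ether, chosen because it spares the exocyclic alkene, the primary TBS ether and the enolisable β,γ-unsaturated ketone that protic acid would isomerise or cyclise.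

Step 18
Reactants: 28 ortho-hydroxyaryl ketone
Product: 30 methyl 3-bromo-5-{[(1R,4aS,5R,6R,8aS)-6-bromo-5-(3-{[tert-butyl(dimethyl)silyl]oxy}propyl)-5,8a-dimethyl-2-methylidenedecahydronaphthalen-1-yl]methyl}-4-hydroxybenzoate, via aryl ethyl carbonate 29 (not isolated)
Conditions: ClCO2Et, Et3N, THF, 0 °C; then NaBH4, H2O, 0 °C → rt
Reagents that add atoms: ethyl chloroformate, CCOC(=O)Cl (ethoxycarbonyl group present in 29 only)
Why: Reductive deoxygenation of an ortho-hydroxyaryl ketone through its O-ethoxycarbonyl derivative, in which borohydride reduces the ketone, the carbonate migrates to the new alkoxide and is expelled to give an ortho-quinone methide, and a second hydride adds at C11, all under conditions that leave both bromides, the ester, the silyl ether and the alkene alone.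

Step 19
Reactants: 30 silyl ether phenol with C11 as CH2
Product: 31 methyl 3-bromo-5-{[(1R,4aS,5R,6R,8aS)-6-bromo-5-(3-hydroxypropyl)-5,8a-dimethyl-2-methylidenedecahydronaphthalen-1-yl]methyl}-4-hydroxybenzoate
Conditions: Bu4NF (1 M in THF, 1.5 equiv), AcOH (1.5 equiv), THF, 0 °C → rt
Reagents that add atoms: none
Why: Fluoride-mediated cleavage of the primary TBS ether, buffered with acetic acid so that neither the methyl ester nor the locked equatorial bromide (which has no antiperiplanar hydrogen for elimination) is touched.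

Step 20
Reactants: 31 primary alcohol
Product: 32 methyl 3-bromo-5-{[(1R,4aS,5R,6R,8aS)-6-bromo-5,8a-dimethyl-2-methylidene-5-(3-oxopropyl)decahydronaphthalen-1-yl]methyl}-4-hydroxybenzoate
Conditions: Dess–Martin periodinane, NaHCO3, CH2Cl2, 0 °C → rt
Reagents that add atoms: none
Why: Dess–Martin oxidation of the primary alcohol to the aldehyde under buffered conditions, tolerated by the electron-poor phenol whose two ortho positions and para position are all substituted.

Step 21
Reactants: 32 aldehyde
Product: 33 methyl 3-bromo-5-{[(1R,4aS,5R,6R,8aS)-6-bromo-5,8a-dimethyl-2-methylidene-5-(4-methylpent-3-en-1-yl)decahydronaphthalen-1-yl]methyl}-4-hydroxybenzoate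
Conditions: iPrPPh3I (3.2 equiv), n-BuLi (3.0 equiv), THF, 0 °C; then 32, −78 °C → rt
Reagents that add atoms: propan-2-ylidene(triphenyl)phosphorane, CC(C)=P(c1ccccc1)(c1ccccc1)c1ccccc1, made in the flask from isopropyltriphenylphosphonium iodide, CC(C)[P+](c1ccccc1)(c1ccccc1)c1ccccc1.[I-]
Why: Wittig olefination with the non-stabilised isopropylidene ylide, used in excess because the phenol consumes one equivalent, gives the trisubstituted alkene, which has no E/Z issue.

Step 22
Reactants: 33 methyl ester of the target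
Product: 34 callophycoic acid H, 3-bromo-5-{[(1R,4aS,5R,6R,8aS)-6-bromo-5,8a-dimethyl-2-methylidene-5-(4-methylpent-3-en-1-yl)decahydronaphthalen-1-yl]methyl}-4-hydroxybenzoic acid
Conditions: LiOH (excess), THF/MeOH/H2O, 60 °C; then 1 M HCl to pH 3, 0 °C
Reagents that add atoms: lithium hydroxide, [Li+].[OH-]
Why: Saponification of the methyl ester, to which the conformationally locked equatorial neopentyl-type bromide is inert, followed by brief cold acidification so that the phenol does not add to the exocyclic alkene.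

**Compound list**

1 | (3-bromopropoxy)(tert-butyl)dimethylsilane | CC(C)(C)[Si](C)(C)OCCCBr | starting material
2 | 3-ethoxy-2-methylcyclohex-2-en-1-one | CCOC1=C(C)C(=O)CCC1 | starting material
3 | (3-{[tert-butyl(dimethyl)silyl]oxy}propyl)magnesium bromide | CC(C)(C)[Si](C)(C)OCCC[Mg]Br | intermediate (not isolated)
4 | 1-(3-{[tert-butyl(dimethyl)silyl]oxy}propyl)-3-ethoxy-2-methylcyclohex-2-en-1-ol (racemic) | CCOC1=C(C)C(O)(CCCO[Si](C)(C)C(C)(C)C)CCC1 | intermediate (not isolated)
5 | 3-(3-{[tert-butyl(dimethyl)silyl]oxy}propyl)-2-methylcyclohex-2-en-1-one | CC1=C(CCCO[Si](C)(C)C(C)(C)C)CCCC1=O | intermediate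
6 | (1R)-3-(3-{[tert-butyl(dimethyl)silyl]oxy}propyl)-2-methylcyclohex-2-en-1-ol | O[C@@H]1CCCC(CCCO[Si](C)(C)C(C)(C)C)=C1C | intermediate
7 | (1R,2R,6R)-6-(3-{[tert-butyl(dimethyl)silyl]oxy}propyl)-1-methyl-7-oxabicyclo[4.1.0]heptan-2-ol | O[C@@H]1CCC[C@]2(CCCO[Si](C)(C)C(C)(C)C)O[C@]12C | intermediate
8 | (1S,6R)-6-(3-{[tert-butyl(dimethyl)silyl]oxy}propyl)-1-methyl-7-oxabicyclo[4.1.0]heptan-2-one | O=C1CCC[C@]2(CCCO[Si](C)(C)C(C)(C)C)O[C@]12C | intermediate
9 | hydrazone of 8 | NN=C1CCC[C@]2(CCCO[Si](C)(C)C(C)(C)C)O[C@]12C | intermediate (not isolated)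
10 | (1R)-1-(3-{[tert-butyl(dimethyl)silyl]oxy}propyl)-2-methylcyclohex-2-en-1-ol | O[C@]1(CCCO[Si](C)(C)C(C)(C)C)C(C)=CCCC1 | intermediate
11 | (2R,3R)-3-bromo-2-(3-{[tert-butyl(dimethyl)silyl]oxy}propyl)-2-methylcyclohexan-1-one | O=C1CCC[C@@H](Br)[C@]1(C)CCCO[Si](C)(C)C(C)(C)C | intermediate
12 | lithium (5R,6R)-5-bromo-6-(3-{[tert-butyl(dimethyl)silyl]oxy}propyl)-6-methylcyclohex-1-en-1-olate | [Li]OC1=CCC[C@@H](Br)[C@]1(C)CCCO[Si](C)(C)C(C)(C)C | intermediate (not isolated)
13 | (2R,3R)-3-bromo-2-(3-{[tert-butyl(dimethyl)silyl]oxy}propyl)-2,6-dimethylcyclohexan-1-one, both C6 epimers | CC1CC[C@@H](Br)[C@](C)(CCCO[Si](C)(C)C(C)(C)C)C1=O | intermediate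
14 | potassium (5R,6R)-5-bromo-6-(3-{[tert-butyl(dimethyl)silyl]oxy}propyl)-2,6-dimethylcyclohex-1-en-1-olate | [K]OC1=C(C)CC[C@@H](Br)[C@]1(C)CCCO[Si](C)(C)C(C)(C)C | intermediate (not isolated)
15 | (5R,6R)-5-bromo-6-(3-{[tert-butyl(dimethyl)silyl]oxy}propyl)-2,6-dimethylcyclohex-1-en-1-yl trifluoromethanesulfonate | CC1=C(OS(=O)(=O)C(F)(F)F)[C@@](C)(CCCO[Si](C)(C)C(C)(C)C)[C@H](Br)CC1 | intermediate
16 | tributyl(ethenyl)stannane | C=C[Sn](CCCC)(CCCC)CCCC | starting material
17 | tert-butyl{3-[(1R,6R)-6-bromo-2-ethenyl-1,3-dimethylcyclohex-2-en-1-yl]propoxy}dimethylsilane | C=CC1=C(C)CC[C@@H](Br)[C@]1(C)CCCO[Si](C)(C)C(C)(C)C | intermediate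
18 | methyl 3-formyl-4-hydroxybenzoate | COC(=O)c1ccc(O)c(C=O)c1 | starting material
19 | methyl 3-bromo-5-formyl-4-hydroxybenzoate | COC(=O)c1cc(Br)c(O)c(C=O)c1 | intermediate
20 | methyl 3-bromo-5-formyl-4-(methoxymethoxy)benzoate | COCOc1c(Br)cc(C(=O)OC)cc1C=O | intermediate
21 | prop-1-yn-1-ylmagnesium bromide | CC#C[Mg]Br | starting material
22 | methyl 3-bromo-5-(1-hydroxybut-2-yn-1-yl)-4-(methoxymethoxy)benzoate (racemic) | CC#CC(O)c1cc(C(=O)OC)cc(Br)c1OCOC | intermediate
23 | methyl 3-bromo-5-(but-2-ynoyl)-4-(methoxymethoxy)benzoate | CC#CC(=O)c1cc(C(=O)OC)cc(Br)c1OCOC | intermediate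
24 | methyl 3-bromo-5-{[(5R,6R,8aR)-6-bromo-5-(3-{[tert-butyl(dimethyl)silyl]oxy}propyl)-2,5,8a-trimethyl-3,5,6,7,8,8a-hexahydronaphthalen-1-yl]carbonyl}-4-(methoxymethoxy)benzoate | CC1=C(C(=O)c2cc(C(=O)OC)cc(Br)c2OCOC)[C@]3(C)CC[C@@H](Br)[C@](C)(CCCO[Si](C)(C)C(C)(C)C)C3=CC1 | intermediate
25 | methyl 3-bromo-5-{[(4aS,5R,6R,8aR)-6-bromo-5-(3-{[tert-butyl(dimethyl)silyl]oxy}propyl)-2,5,8a-trimethyl-3,4,4a,5,6,7,8,8a-octahydronaphthalen-1-yl]carbonyl}-4-(methoxymethoxy)benzoate | CC1=C(C(=O)c2cc(C(=O)OC)cc(Br)c2OCOC)[C@]3(C)CC[C@@H](Br)[C@](C)(CCCO[Si](C)(C)C(C)(C)C)[C@H]3CC1 | intermediate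
26 | methyl 3-bromo-5-{[(1R,4aS,5R,6R,8aR)-6-bromo-5-(3-{[tert-butyl(dimethyl)silyl]oxy}propyl)-5,8a-dimethyl-2-methylidenedecahydronaphthalen-1-yl]carbonyl}-4-(methoxymethoxy)benzoate | C=C1CC[C@@H]2[C@@](C)(CCCO[Si](C)(C)C(C)(C)C)[C@H](Br)CC[C@@]2(C)[C@@H]1C(=O)c1cc(C(=O)OC)cc(Br)c1OCOC | intermediate
27 | as 26 with a trimethylsilyloxy group in place of the methoxymethoxy group | C=C1CC[C@@H]2[C@@](C)(CCCO[Si](C)(C)C(C)(C)C)[C@H](Br)CC[C@@]2(C)[C@@H]1C(=O)c1cc(C(=O)OC)cc(Br)c1O[Si](C)(C)C | intermediate (not isolated)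
28 | methyl 3-bromo-5-{[(1R,4aS,5R,6R,8aR)-6-bromo-5-(3-{[tert-butyl(dimethyl)silyl]oxy}propyl)-5,8a-dimethyl-2-methylidenedecahydronaphthalen-1-yl]carbonyl}-4-hydroxybenzoate | C=C1CC[C@@H]2[C@@](C)(CCCO[Si](C)(C)C(C)(C)C)[C@H](Br)CC[C@@]2(C)[C@@H]1C(=O)c1cc(C(=O)OC)cc(Br)c1O | intermediate
29 | as 28 with an ethoxycarbonyloxy group in place of the phenolic hydroxyl | C=C1CC[C@@H]2[C@@](C)(CCCO[Si](C)(C)C(C)(C)C)[C@H](Br)CC[C@@]2(C)[C@@H]1C(=O)c1cc(C(=O)OC)cc(Br)c1OC(=O)OCC | intermediate (not isolated)
30 | methyl 3-bromo-5-{[(1R,4aS,5R,6R,8aS)-6-bromo-5-(3-{[tert-butyl(dimethyl)silyl]oxy}propyl)-5,8a-dimethyl-2-methylidenedecahydronaphthalen-1-yl]methyl}-4-hydroxybenzoate | C=C1CC[C@@H]2[C@@](C)(CCCO[Si](C)(C)C(C)(C)C)[C@H](Br)CC[C@@]2(C)[C@@H]1Cc1cc(C(=O)OC)cc(Br)c1O | intermediate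
31 | methyl 3-bromo-5-{[(1R,4aS,5R,6R,8aS)-6-bromo-5-(3-hydroxypropyl)-5,8a-dimethyl-2-methylidenedecahydronaphthalen-1-yl]methyl}-4-hydroxybenzoate | C=C1CC[C@@H]2[C@@](C)(CCCO)[C@H](Br)CC[C@@]2(C)[C@@H]1Cc1cc(C(=O)OC)cc(Br)c1O | intermediate
32 | methyl 3-bromo-5-{[(1R,4aS,5R,6R,8aS)-6-bromo-5,8a-dimethyl-2-methylidene-5-(3-oxopropyl)decahydronaphthalen-1-yl]methyl}-4-hydroxybenzoate | C=C1CC[C@@H]2[C@@](C)(CCC=O)[C@H](Br)CC[C@@]2(C)[C@@H]1Cc1cc(C(=O)OC)cc(Br)c1O | intermediate
33 | methyl 3-bromo-5-{[(1R,4aS,5R,6R,8aS)-6-bromo-5,8a-dimethyl-2-methylidene-5-(4-methylpent-3-en-1-yl)decahydronaphthalen-1-yl]methyl}-4-hydroxybenzoate | C=C1CC[C@@H]2[C@@](C)(CCC=C(C)C)[C@H](Br)CC[C@@]2(C)[C@@H]1Cc1cc(C(=O)OC)cc(Br)c1O | intermediate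
34 | callophycoic acid H, 3-bromo-5-{[(1R,4aS,5R,6R,8aS)-6-bromo-5,8a-dimethyl-2-methylidene-5-(4-methylpent-3-en-1-yl)decahydronaphthalen-1-yl]methyl}-4-hydroxybenzoic acid | C=C1CC[C@@H]2[C@@](C)(CCC=C(C)C)[C@H](Br)CC[C@@]2(C)[C@@H]1Cc1cc(C(=O)O)cc(Br)c1O | target

**Step count and risks**

Total: 22 steps. Longest linear sequence: 18 steps (steps 1–9 and 14–22); the aryl branch (steps 10–13) joins at step 14.

Steps most likely to fail:

1. Step 14. The cycloaddition at the fully substituted C10 terminus may be slower than thermal decomposition or polymerisation of the partners, or regio- and facial selectivity may erode at the temperature required. Fallback, setting out from 17 and returning at 24: the diene 17 would be combined with commercial but-2-ynal under Me2AlCl catalysis (CH2Cl2, −78 → −20 °C), a smaller and more strongly activated dienophile that forms the same two bonds, to give the dienal F1. The aryl group would then be added as a nucleophile. Commercial methyl 3,5-dibromo-4-hydroxybenzoate would be protected (MOMCl, iPr2NEt) to methyl 3,5-dibromo-4-(methoxymethoxy)benzoate F2. One of its two equivalent bromines would be exchanged (iPrMgCl·LiCl, THF, −20 °C) to give the arylmagnesium chloride F3, which would add to F1 to give the secondary carbinol F4. Dess–Martin oxidation of F4 gives 24.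

2. Step 16. Over-irradiation may drive secondary photochemistry of the product aryl ketone (acyl shift, hydrogen abstraction from the C10 methyl or the MOM group), C–Br homolysis may occur, or the dienol may simply revert to the conjugated ketone. Fallback, setting out from 25 and returning at 26: ground-state deconjugation, in which 25 would be deprotonated at the C12 methyl (the γ-position cis to the carbonyl) with KN(SiMe3)2 in THF at −78 °C to the extended potassium dienolate F5, which would be quenched kinetically at C9 by inverse addition to AcOH/THF at −78 °C to give 26.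

3. Step 6. The bromonium ion may be captured by the tertiary hydroxyl (epoxide formation) or by the silyl ether oxygen (bromo-etherification), or the ring bond may migrate (ring contraction) instead of the side chain. Fallback, setting out from 1 and returning at 11: the quaternary centre would be made by the oxygen analogue of the shift with methyl as the migrating group. Zinc insertion into 1 (Zn dust, LiCl, THF, 50 °C) gives the alkylzinc bromide F6, and Negishi coupling with commercial 2-iodocyclohex-2-en-1-one (Pd(PPh3)4, THF, rt → 40 °C) gives the 2-substituted enone F7. Catalytic asymmetric addition of Me2Zn (Ti(OiPr)4, the bis(sulfonamide)diol ligand from trans-cyclohexane-1,2-diamine and camphor-10-sulfonyl chloride, toluene, rt; the ligand enantiomer that delivers the (R)-carbinol) gives the tertiary allylic alcohol F8. Hydroxyl-directed epoxidation (VO(acac)2, t-BuOOH) gives the syn epoxy alcohol F9. BF3·OEt2 in CH2Cl2 at −78 °C triggers the semipinacol shift of methyl anti to the epoxide C–O bond and gives the (2S,3S)-hydroxy ketone F10, with hydroxyl cis to the side chain. Appel bromination (CBr4, PPh3) with inversion gives 11; this neopentyl-type displacement is expected to be only moderately efficient.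

Further compounds
F1 | step 14 | (5R,6R,8aR)-6-bromo-5-(3-{[tert-butyl(dimethyl)silyl]oxy}propyl)-2,5,8a-trimethyl-3,5,6,7,8,8a-hexahydronaphthalene-1-carbaldehyde | CC1=C(C=O)[C@]2(C)CC[C@@H](Br)[C@](C)(CCCO[Si](C)(C)C(C)(C)C)C2=CC1
F2 | step 14 | methyl 3,5-dibromo-4-(methoxymethoxy)benzoate | COCOc1c(Br)cc(C(=O)OC)cc1Br
F3 | step 14 | [3-bromo-5-(methoxycarbonyl)-2-(methoxymethoxy)phenyl]magnesium chloride | COCOc1c(Br)cc(C(=O)OC)cc1[Mg]Cl
F4 | step 14 | methyl 3-bromo-5-{hydroxy[(5R,6R,8aR)-6-bromo-5-(3-{[tert-butyl(dimethyl)silyl]oxy}propyl)-2,5,8a-trimethyl-3,5,6,7,8,8a-hexahydronaphthalen-1-yl]methyl}-4-(methoxymethoxy)benzoate (carbinol epimers) | CC1=C(C(O)c2cc(C(=O)OC)cc(Br)c2OCOC)[C@]3(C)CC[C@@H](Br)[C@](C)(CCCO[Si](C)(C)C(C)(C)C)C3=CC1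
F5 | step 16 | potassium dienolate of 25 (C8=C12 and C9=C11 double bonds, O–K on C11) | C=C1CC[C@@H]2[C@@](C)(CCCO[Si](C)(C)C(C)(C)C)[C@H](Br)CC[C@@]2(C)C1=C(O[K])c1cc(C(=O)OC)cc(Br)c1OCOC
F6 | step 6 | (3-{[tert-butyl(dimethyl)silyl]oxy}propyl)zinc bromide | CC(C)(C)[Si](C)(C)OCCC[Zn]Br
F7 | step 6 | 2-(3-{[tert-butyl(dimethyl)silyl]oxy}propyl)cyclohex-2-en-1-one | O=C1CCCC=C1CCCO[Si](C)(C)C(C)(C)C
F8 | step 6 | (1R)-2-(3-{[tert-butyl(dimethyl)silyl]oxy}propyl)-1-methylcyclohex-2-en-1-ol | C[C@@]1(O)CCCC=C1CCCO[Si](C)(C)C(C)(C)C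
F9 | step 6 | (1S,2R,6S)-1-(3-{[tert-butyl(dimethyl)silyl]oxy}propyl)-2-methyl-7-oxabicyclo[4.1.0]heptan-2-ol (epoxide cis to hydroxyl) | C[C@@]1(O)CCC[C@@H]2O[C@]12CCCO[Si](C)(C)C(C)(C)C
F10 | step 6 | (2S,3S)-2-(3-{[tert-butyl(dimethyl)silyl]oxy}propyl)-3-hydroxy-2-methylcyclohexan-1-one | O=C1CCC[C@H](O)[C@]1(C)CCCO[Si](C)(C)C(C)(C)C
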